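The constants used here were chosen freely.

I began with one ratio: the rate at which starting material went to open dimer over the rate at which it closed to ring.

    starting material → ring (k1 = 0.015 s⁻¹)
    2 starting material → open dimer (k2 = 0.036 M⁻¹ s⁻¹)
    ring ⇌ isomer of the product (K3 = 0.20, k3 = 0.018 s⁻¹)

common to all: starting material 0.91 M
- south: time 20 min; a tube with plug flow, the mixed feed as stated, residence time 20 min
- west: one stirred flow tank at steady state, fed with the mixture as stated, mean residence time 100 min
- south-east: time 20 min; a closed flask charged with all of it at once and left for 20 min
- north-east: a single well-mixed tank run continuously and read at steady state, 20 min in it on average

- percent here means starting material units held: one open dimer counts as two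
- where a step has two of a species, its rate is k times that concentration squared, and two are used at each turn
- the stated concentrations are those of everything mixed, before any reaction; amounts are the same in each set-up
- run time (south): 20 min

- the set-up with the highest share of ring in all that became ring or open dimer or isomer of the product, at the outlet or at the end ("none" if the first two lie within 2 percentage points) (south / west / south-east / north-east / none)
- share of ring in all that became ring or open dimer or isomer of the product, at the outlet or at the end, south
- share of ring in all that became ring or open dimer or isomer of the product, at the outlet or at the end, west
- share of ring in all that became ring or open dimer or isomer of the product, at the outlet or at the end, south-east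
- share of ring in all that became ring or open dimer or isomer of the product, at the outlet or at the end, north-east

With c the concentration of starting material, that ratio was c/C, a selectivity factor. Here C = 0.015 s⁻¹/(2 × 0.036 M⁻¹ s⁻¹) = 0.208 M is the crossover concentration. So of the starting material lost at any moment, the part C/(C + c) closed. The charge F = 0.91 M stood at 4.37 times C.

Closed material did not stay ring. The forward half-life of the ring-to-isomer step was 0.64 min, short against 20 min, so I took that pair as equilibrated, with ring at 83.3% of it. Ring closure alone halved the starting material in 0.770 min, so I let c fall the whole way in the tube and the closed flask.

My reckoning, set-up by set-up, gave the c that each one worked at and its share of ring: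

- south and south-east: c swept down from F; share = 83.3% × (C/F) × ln((C + F)/C) = 32.1%
- north-east: c held at 0.0405 M; share = 83.3% × C/(C + c) = 69.8%
- west: c held at 0.00957 M; share = 83.3% × C/(C + c) = 79.7%

The first line holds two set-ups, since a slice of the tube lives what the closed flask lives. Its share is 83.3% of the average of C/(C + c) over the fall from F, and that fall starts at 4.37 times C.

The second line is different. North-east sat at the one c where feed minus outflow matched reaction, and that c lay below C.

The third line, west, has the longer stay, 100 min, and its c came out lower still. So I chose west, ahead of north-east by 9.9 percentage points.

The forecast named west, with south 32.1%, west 79.7%, south-east 32.1% and north-east 69.9% against my 69.8%, on the ground that “stirred tanks favour ring”.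

The simulation gave west, with south 32.1%, west 79.7%, south-east 32.1% and north-east 69.9%. In south-east, charged above C, open dimer ended at 61.5% of the charge against ring at 32.1%. For a neighbour of south-east charged with 0.36 M, the first line with the same C gave 48.3%, and that neighbour's share stood at 48.4%.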